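The oxolane (O1, C2 veratryl, C3, C4, C5 syringyl) is disconnected at C2–C3. C2 is benzylic and bonded to O1, so a planar, stabilised radical can be generated there from a carboxylic acid, and the C3 methyl is read as the terminus of a former vinyl group. One photoredox operation then loses CO2, closes the ring 5-exo, forms C2–C3, sets C2 and C3 and converts =CH2 into the C3 methyl. The precursor is an open-chain ether: an α-veratryl-α-alkoxyacetic acid (acid carbon stereorandom) whose alkoxy part is the anti (1S,2S) homoallylic alcohol carrying C5, C4 and the vinyl group, with the syringyl phenol benzylated.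

Key step: step 6

Remark on configuration: in this numbering the target is (2R,3S,4S,5S). The C2 veratryl group is cis to the C3 methyl, the C3 and C4 methyls are trans, the C4 methyl is trans to the C5 syringyl group, and the two aryl groups are cis. A trans C4/C5 pair in the ring corresponds to the anti homoallylic alcohol.

Step 1
Reactants: 1 syringaldehyde (4-hydroxy-3,5-dimethoxybenzaldehyde)
Product: 2 4-(benzyloxy)-3,5-dimethoxybenzaldehyde
Conditions: BnBr, K2CO3, DMF, 60 °C
Reagents that add atoms: benzyl bromide, BrCc1ccccc1
Why: Williamson ether synthesis on an acidic, formyl-activated phenol; the benzyl group keeps the phenol away from the carbenoid of step 4 and from oxidation in step 6, and it tolerates base, peroxide work-up and radicals.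

Step 2
Reactants: 2 4-(benzyloxy)-3,5-dimethoxybenzaldehyde; 3 trans-2-butene; 4 (−)-B-methoxydiisopinocampheylborane, (−)-Ipc2BOMe, the reagent derived from (+)-α-pinene
Product: 9 (1S,2S)-1-[4-(benzyloxy)-3,5-dimethoxyphenyl]-2-methylbut-3-en-1-ol (anti), via (E)-crotylpotassium 5 (not isolated), via potassium borate complex 6 (not isolated), via (E)-crotyldiisopinocampheylborane 7 (not isolated), via borinic ester 8 (not isolated)
Conditions: 3 (excess), KOt-Bu, n-BuLi, THF, −78 to −45 °C; 4, −78 °C; BF3·OEt2, then 2, −78 °C; NaOH, H2O2, 0 °C to rt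
Reagents that add atoms: none
Why: Brown asymmetric crotylboration: low-temperature metalation of 3 keeps the E geometry, borane 7 adds through a closed Zimmerman–Traxler chair so that the E geometry becomes the anti C4/C5 pair, and the isopinocampheyl groups from (+)-α-pinene direct attack to the Si face of 2, which sets C5 as S and C4 as S.

Step 3
Reactants: 10 methyl (3,4-dimethoxyphenyl)acetate
Product: 11 methyl 2-diazo-2-(3,4-dimethoxyphenyl)acetate
Conditions: 4-acetamidobenzenesulfonyl azide, DBU, MeCN, 0 °C to rt
Reagents that add atoms: 4-acetamidobenzenesulfonyl azide, CC(=O)Nc1ccc(cc1)S(=O)(=O)N=[N+]=[N-]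
Why: Regitz diazo transfer to a CH2 group activated by both aryl and ester, the standard entry to aryl diazoacetates.

Step 4
Reactants: 9 (1S,2S)-1-[4-(benzyloxy)-3,5-dimethoxyphenyl]-2-methylbut-3-en-1-ol; 11 methyl 2-diazo-2-(3,4-dimethoxyphenyl)acetate
Product: 12 methyl 2-{[(1S,2S)-1-(4-benzyloxy-3,5-dimethoxyphenyl)-2-methylbut-3-en-1-yl]oxy}-2-(3,4-dimethoxyphenyl)acetate, both epimers at the ester α-carbon
Conditions: Rh2(OAc)4 (1 mol %), 4 Å MS, CH2Cl2, rt, slow addition of 11 (1.5 equiv)
Reagents that add atoms: none
Why: Rhodium-carbenoid O–H insertion (oxonium ylide, then proton shift), which for a donor/acceptor carbenoid is much faster at a hydroxyl group than cyclopropanation of a monosubstituted alkene; the neutral medium leaves C4 and C5 untouched, and the new centre forms unselectively, which does not matter because step 6 erases it.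

Step 5
Reactants: 12 methyl ester described in step 4
Product: 14 2-(3,4-dimethoxyphenyl)-2-{[(1S,2S)-1-(4-benzyloxy-3,5-dimethoxyphenyl)-2-methylbut-3-en-1-yl]oxy}acetic acid, both epimers at the acid α-carbon, via lithium carboxylate 13 (not isolated)
Conditions: LiOH, THF/MeOH/H2O, rt; cold 1 M HCl to pH 3–4
Reagents that add atoms: lithium hydroxide, [Li+].[OH-]
Why: Ester saponification by addition–elimination; enolisation can only scramble the already stereorandom α-carbon, and the ethers and the vinyl group are inert to hydroxide.

Step 6
Reactants: 14 the acid described in step 5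
Product: 17 (2R,3S,4S,5S)-5-[4-(benzyloxy)-3,5-dimethoxyphenyl]-2-(3,4-dimethoxyphenyl)-3,4-dimethyloxolane, via benzylic radical 15 (not isolated), via primary radical 16 (not isolated)
Conditions: [Ir(dF(CF3)ppy)2(dtbbpy)]PF6 (2 mol %), 2,4,6-triisopropylbenzenethiol (20 mol %), Cs2CO3 (20 mol %), degassed MeCN (0.01 M), blue LEDs (450 nm), rt
Reagents that add atoms: none
Why: The photoexcited trivalent iridium complex oxidises the carboxylate of 14, both epimers lose CO2 to the same planar, O1-conjugated benzylic radical 15, 15 adds to the inner vinyl carbon to give primary radical 16, 16 takes H from the arenethiol, and the thiyl radical is returned to thiol by the divalent iridium complex and a proton from 14, so the cycle is redox-neutral. The closest known reaction types are the photoredox hydrodecarboxylation of α-oxy and arylacetic acids with thiol or disulfide co-catalysts and the polar-radical-crossover oxolane syntheses in which a photogenerated benzylic radical closes 5-exo on an unactivated allyl group before hydrogen-atom transfer; an α-oxy, aryl-stabilised radical meeting a plain vinyl group sits at the demanding end of that scope. The oxolane closes 5-exo-trig through a Beckwith–Houk chair in which the C5 aryl, the C4 methyl and the C2 aryl are all pseudo-equatorial. C3 is set by the resident C4 and C5 centres, since that chair places the nascent CH2 radical trans to the C4 methyl and cis to the C5 aryl, and C2 is set by the rotamer about the partly π-bonded O1–C2 bond, the veratryl group pointing away from C5 and so ending cis to both the C3 substituent and the C5 aryl. The step needs ring closure to outrun hydrogen transfer to 15 and needs 16 to be trapped before it can reopen or drift to the 6-endo isomer: an arenethiol delivers H to a primary alkyl radical orders of magnitude faster than to a stabilised benzylic one, the vicinal C4/C5 substituents pre-fold the chain onto the unhindered terminal alkene, and low thiol loading at high dilution widens the gap. A hindered arenethiol is chosen over an alkanethiol because its thiyl radical adds to the vinyl group only reversibly (no thiol–ene loss) and is too weak an abstractor to reopen the C2–H or C5–H bonds of 17, which preserves the kinetic C2/C3 cis pair.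

Step 7
Reactants: 17 O-benzyl ether of the target
Product: 18 4-[(2S,3S,4S,5R)-5-(3,4-dimethoxyphenyl)-3,4-dimethyloxolan-2-yl]-2,6-dimethoxyphenol, the target, (2R,3S,4S,5S) in the route numbering
Conditions: H2 (1 atm), 10% Pd/C, EtOAc, rt, stopped at consumption of 17
Reagents that add atoms: none
Why: Catalytic hydrogenolysis of an aryl benzyl ether, which at 1 atm in a neutral solvent is far faster than cleavage of the hindered ring C2–O1 and C5–O1 bonds, so no stereocentre is touched.

Compound list
1 | syringaldehyde | COc1cc(C=O)cc(OC)c1O | starting material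
2 | 4-(benzyloxy)-3,5-dimethoxybenzaldehyde | COc1cc(C=O)cc(OC)c1OCc1ccccc1 | intermediate
3 | trans-2-butene | C/C=C/C | starting material
4 | (−)-B-methoxydiisopinocampheylborane | COB([C@@H]1C[C@@H]2C[C@H]([C@H]1C)C2(C)C)[C@@H]1C[C@@H]2C[C@H]([C@H]1C)C2(C)C | starting material
5 | (E)-crotylpotassium | C/C=C/[CH2-].[K+] | intermediate
6 | potassium (E)-crotyl(methoxy)diisopinocampheylborate | [K+].C/C=C/C[B-](OC)([C@@H]1C[C@@H]2C[C@H]([C@H]1C)C2(C)C)[C@@H]1C[C@@H]2C[C@H]([C@H]1C)C2(C)C | intermediate
7 | (E)-crotyldiisopinocampheylborane | C/C=C/CB([C@@H]1C[C@@H]2C[C@H]([C@H]1C)C2(C)C)[C@@H]1C[C@@H]2C[C@H]([C@H]1C)C2(C)C | intermediate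
8 | diisopinocampheylborinic ester of alcohol 9 | B([C@@H]1C[C@@H]2C[C@H]([C@H]1C)C2(C)C)([C@@H]1C[C@@H]2C[C@H]([C@H]1C)C2(C)C)O[C@H](c1cc(OC)c(OCc2ccccc2)c(OC)c1)[C@@H](C)C=C | intermediate
9 | (1S,2S)-1-[4-(benzyloxy)-3,5-dimethoxyphenyl]-2-methylbut-3-en-1-ol | O[C@H](c1cc(OC)c(OCc2ccccc2)c(OC)c1)[C@@H](C)C=C | intermediate
10 | methyl (3,4-dimethoxyphenyl)acetate | COC(=O)Cc1ccc(OC)c(OC)c1 | starting material
11 | methyl 2-diazo-2-(3,4-dimethoxyphenyl)acetate | COC(=O)C(=[N+]=[N-])c1ccc(OC)c(OC)c1 | intermediate
12 | methyl 2-{[(1S,2S)-1-(4-benzyloxy-3,5-dimethoxyphenyl)-2-methylbut-3-en-1-yl]oxy}-2-(3,4-dimethoxyphenyl)acetate, α-epimers | COc1ccc(C(C(=O)OC)O[C@H](c2cc(OC)c(OCc3ccccc3)c(OC)c2)[C@@H](C)C=C)cc1OC | intermediate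
13 | lithium salt of acid 14 | [Li+].COc1ccc(C(C(=O)[O-])O[C@H](c2cc(OC)c(OCc3ccccc3)c(OC)c2)[C@@H](C)C=C)cc1OC | intermediate
14 | 2-(3,4-dimethoxyphenyl)-2-{[(1S,2S)-1-(4-benzyloxy-3,5-dimethoxyphenyl)-2-methylbut-3-en-1-yl]oxy}acetic acid, α-epimers | COc1ccc(C(C(=O)O)O[C@H](c2cc(OC)c(OCc3ccccc3)c(OC)c2)[C@@H](C)C=C)cc1OC | intermediate
15 | α-alkoxy benzylic (C2) radical formed from 14 by loss of CO2 | COc1ccc([CH]O[C@H](c2cc(OC)c(OCc3ccccc3)c(OC)c2)[C@@H](C)C=C)cc1OC | intermediate
16 | cyclised primary radical (CH2 radical on C3 of the oxolane) | COc1ccc([C@@H]2O[C@H](c3cc(OC)c(OCc4ccccc4)c(OC)c3)[C@@H](C)[C@@H]2[CH2])cc1OC | intermediate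
17 | (2R,3S,4S,5S)-5-[4-(benzyloxy)-3,5-dimethoxyphenyl]-2-(3,4-dimethoxyphenyl)-3,4-dimethyloxolane | COc1ccc([C@@H]2O[C@H](c3cc(OC)c(OCc4ccccc4)c(OC)c3)[C@@H](C)[C@@H]2C)cc1OC | intermediate
18 | 4-[(2S,3S,4S,5R)-5-(3,4-dimethoxyphenyl)-3,4-dimethyloxolan-2-yl]-2,6-dimethoxyphenol | COc1ccc([C@@H]2O[C@H](c3cc(OC)c(O)c(OC)c3)[C@@H](C)[C@@H]2C)cc1OC | target

Total step count: 7. Longest linear sequence: 6 steps (steps 1, 2, 4, 5, 6, 7, from syringaldehyde); step 3 is a one-step side branch.

Steps most likely to fail

Step 6. Addition of the stabilised radical to an unpolarised alkene may be too slow. Premature hydrogen transfer or radical dimerisation could then take over, and face selectivity at C2 may be modest. The fallback uses a polarity-matched acceptor and sets out from acid 14.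
- Cross-metathesis of 14 with phenyl vinyl sulfone (second-generation Grubbs catalyst, CH2Cl2, reflux) should give the (E)-vinyl sulfone acid F1.
- Irradiation of F1 with [Ir(dF(CF3)ppy)2(dtbbpy)]PF6 and K2HPO4 in DMF, without thiol, is an intramolecular decarboxylative Giese addition. This is a well-established reaction of nucleophilic α-oxy radicals with vinyl sulfones. It closes the same C2–C3 bond 5-exo, and the α-sulfonyl radical is then reduced and protonated to the 3-(phenylsulfonylmethyl)oxolane F2.
- Reductive desulfonylation (Mg, MeOH) turns CH2SO2Ph into the C3 methyl and rejoins the route at 17.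

Step 4. The flanked secondary hydroxyl group may attack the carbenoid slowly. That would allow cyclopropanation of the vinyl group, insertion into traces of water or carbene dimerisation. The fallback replaces carbenoid chemistry by substitution and sets out from diazo ester 11.
- Dry HCl in Et2O at 0 °C protonates the diazo carbon and chloride captures it, giving methyl 2-chloro-2-(3,4-dimethoxyphenyl)acetate F3.
- Alcohol 9 is then alkylated by F3 under Ag2O in CH2Cl2. Halide abstraction is assisted by the veratryl group and the medium stays non-basic and non-acidic. This rejoins the route at 12.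

Step 2. Loss of E geometry in the crotyl anion, or a boratropic shift on warming, would leak the syn series. Facial selectivity on this electron-rich aldehyde may also be incomplete. The fallback replaces the stoichiometric chiral borane by a configurationally stable achiral boronate with a chiral Brønsted acid, and sets out from aldehyde 2.
- Commercial (E)-crotylboronic acid pinacol ester is used with 5 mol % of 3,3'-bis(2,4,6-triisopropylphenyl)-BINOL hydrogen phosphate in toluene at −30 °C. The enantiomer of the acid that directs attack to the Si face of 2 is chosen.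
- The reaction passes through the same closed chair (anti) to the O-boryl ether F4, which is hydrolysed on work-up and rejoins the route at 9.

Further compounds
F1 | step 6 | (E)-phenylsulfonylvinyl analogue of acid 14, α-epimers | COc1ccc(C(C(=O)O)O[C@H](c2cc(OC)c(OCc3ccccc3)c(OC)c2)[C@@H](C)/C=C/S(=O)(=O)c2ccccc2)cc1OC
F2 | step 6 | analogue of 17 bearing CH2SO2Ph in place of the C3 methyl, same relative and absolute configuration | COc1ccc([C@@H]2O[C@H](c3cc(OC)c(OCc4ccccc4)c(OC)c3)[C@@H](C)[C@@H]2CS(=O)(=O)c2ccccc2)cc1OC
F3 | step 4 | methyl 2-chloro-2-(3,4-dimethoxyphenyl)acetate (racemic) | COC(=O)C(Cl)c1ccc(OC)c(OC)c1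
F4 | step 2 | O-(4,4,5,5-tetramethyl-1,3,2-dioxaborolan-2-yl) ether of alcohol 9 | CC1(C)OB(O[C@H](c2cc(OC)c(OCc3ccccc3)c(OC)c2)[C@@H](C)C=C)OC1(C)C
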